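Count the target's age.

in all of them: free catalyst 10 mM; time 3.0 h
- west: starting material 0.050 M; coupling partner 0.0600 M (fed, over 2.0 h); all else is in the flask from the start; the feed brings no volume worth counting
- north: starting material 0.050 M (fed, over 2.0 h); coupling partner 0.0600 M; all else is in the flask from the start; the feed brings no volume worth counting
- south: starting material 0.050 M; coupling partner 0.0600 M; everything together at the start
- south-east: starting material 0.050 M; coupling partner 0.0600 M (in portions, 3, over 2.0 h); first portion at the start, last at 2.0 h

    starting material + free catalyst → catalyst intermediate A (k1 = 1.4 /M/s)
    coupling partner + catalyst intermediate A → catalyst intermediate B (k2 = 0.20 /M/s)
    catalyst intermediate B ⇌ free catalyst + target (K3 = 0.093 M, k3 = 0.0092 /s)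
    catalyst intermediate A + target → spent catalyst (k4 = 0.0017 /M/s)
    target ⇌ isomer of the product (K5 = 13, k5 = 2.4 × 10⁻⁴ /s)

- percentages count the starting material that a species holds: one spent catalyst counts as two
- run time (west): 3.0 h

1. the flask that comes out highest in amount of target, in percent of the starting material charged, or "all alike" when all lie within 1.5 percentage points (west / north / south / south-east / all alike)
2. target at the end, in percent of the starting material charged, west
3. target at the end, in percent of the starting material charged, north
4. target at the end, in percent of the starting material charged, south
5. target at the end, in percent of the starting material charged, south-east

- The target is made and then turns into its isomer, so you need the rate of that turning. Take λ, the rate at which target's excess over its equilibrium share dies away, with both directions counted: 0.930 /h, a relaxation half-life of 0.745 h. The equilibrium share is 7.14%.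
- Bench rule for a feed: target is born as fast as the feed brings starting material. A feed then keeps 17.9% of the excess at 3.0 h, so my north comes to 23.8%.
- The rule needs the catalyst to keep up. With all of it held as catalyst intermediate B, it releases target 13.2 times faster than north's feed brings starting material. The border is a feed time of 9.06 min.
- South has no feed, so the rule stops there. That 9.06 min is a floor, reckoned with all the catalyst as catalyst intermediate B, and the uptake of starting material and of coupling partner takes time as well, so south's target is born later than that. As a crude count that makes the target too old, I still take south's target as born at the start. That keeps 6.13% of the excess and gives 12.8%.
- West feeds the coupling partner, and starting material is the limiting reagent because its charge is smaller than the partner's. West's feed has matched it after 1.67 h, so west's target is older than north's, and I get 20.8%.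
- The forecast names north: north 23.3% (21.5% to 25%), south-east 21.5% (19% to 24%), west 19.5% (17.5% to 21.5%), south 14% (12.5% to 15.5%). Its ground is that “the flask that makes its target latest keeps the most”. My north stands above its figure, and my south below.
- North comes out highest at 25.4%, with south-east at 22.5%, west at 22.2% and south at 14.5%. With the turning struck out, north gives 91.9%. North's 25.4% stands 1.6 percentage points above my count. Run λ on from that reading for 9.00 h more, and 0.0232% of the excess is left, which puts the reckoning at the equilibrium share of 7.14%. North left until 12 h holds 7.03%.

All constants are invented; the run is a simulation.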